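**Retrosynthetic overview**
1. Lignan numbering: Ar1 = free guaiacyl on C7, Ar2 = prenyloxyaryl on C7', fusion bond C8–C8'. Ring A = O7–C7–C8–C8'–C9' and ring B = O9–C9–C8–C8'–C7'.
2. Feature used: C9' is a bare CH2 bonded only to O7 and C8', and C7' sits next to a para-oxygenated aryl that can carry positive charge. Breaking C8'–C9' and C7'–O9 and tying C9' to O9 turns the bicyclic core into an isomeric formaldehyde acetal, a cis-4-aryl-5-[(E)-styryl]-1,3-dioxane.
3. In the forward sense one Lewis acid operation rebuilds the core from that dioxane: ring A first (C8'–C9'), ring B second (C7'–O9). C8' and C7' are created there.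
4. The dioxane comes from dimethoxymethane and a syn 1,3-diol. The diol comes from an Evans syn aldol (sets C7 and C8) between a styrylacetyl imide (Wittig reaction on O-silyl vanillin) and O-pivaloyl vanillin.
5. Endgame: the silyl and pivaloyl masks on the two phenols are removed in turn, so only Ar2 is prenylated.

Key step: step 8

Remark: O7 and O9 denote the oxygen atoms bonded to C7 and C9 in every intermediate. The minor (Z)-alkene expected from step 2 is assumed to be removed at the stage of acid 5.

**Step 1**
Reactants: 1 vanillin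
Product: 2 4-(tert-butyldimethylsilyloxy)-3-methoxybenzaldehyde
Conditions: TBSCl, imidazole, CH2Cl2, 0 °C to rt
Reagents that add atoms: tert-butyldimethylsilyl chloride, CC(C)(C)[Si](C)(C)Cl
Why: Imidazole-promoted O-silylation of a phenol is a routine protection that leaves the aldehyde untouched and keeps the para oxygen of Ar2 electron-releasing for the later cation.

**Step 2**
Reactants: 2 4-(tert-butyldimethylsilyloxy)-3-methoxybenzaldehyde; 3 (2-carboxyethyl)triphenylphosphonium bromide
Product: 5 (E)-4-[4-(tert-butyldimethylsilyloxy)-3-methoxyphenyl]but-3-enoic acid, via sodium ylide carboxylate 4 (not isolated)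
Conditions: 3, NaN(SiMe3)2 (2.1 equiv), THF, 0 °C; 2, −78 °C to rt; 1 M HCl to pH 3
Reagents that add atoms: sodium hexamethyldisilazide, C[Si](C)(C)[N-][Si](C)(C)C.[Na+] (sodium ion carried only by intermediate 4, none in 5)
Why: Wittig olefination with a carboxylate-bearing ylide, which with aromatic aldehydes is known to favour the (E)-alkene, should give the β,γ-unsaturated acid whose double bond stays conjugated to the aryl ring.

**Step 3**
Reactants: 5 (E)-4-[4-(tert-butyldimethylsilyloxy)-3-methoxyphenyl]but-3-enoic acid; 6 (S)-4-benzyl-2-oxazolidinone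
Product: 8 (S)-4-benzyl-3-{(E)-4-[4-(tert-butyldimethylsilyloxy)-3-methoxyphenyl]but-3-enoyl}oxazolidin-2-one, via mixed pivalic anhydride 7 (not isolated)
Conditions: PivCl, Et3N, THF, −20 °C; LiCl, 6, −20 °C to rt
Reagents that add atoms: pivaloyl chloride, CC(C)(C)C(=O)Cl (atoms carried only by intermediate 7, none in 8)
Why: Mixed-anhydride N-acylation of the oxazolidinone assisted by LiCl needs only Et3N as base, so the β,γ-double bond should not slip into conjugation, and the nucleophile attacks the less hindered carbonyl of 7.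

**Step 4**
Reactants: 1 vanillin
Product: 9 4-formyl-2-methoxyphenyl pivalate
Conditions: PivCl, Et3N, DMAP (cat.), CH2Cl2, 0 °C to rt
Reagents that add atoms: pivaloyl chloride, CC(C)(C)C(=O)Cl
Why: DMAP-catalysed acylation of the phenol gives a hindered aryl ester that withdraws electron density from Ar1, should survive the later Lewis acid, fluoride and carbonate steps, and makes the aldehyde more electrophilic.

**Step 5**
Reactants: 8 (S)-4-benzyl-3-{(E)-4-[4-(tert-butyldimethylsilyloxy)-3-methoxyphenyl]but-3-enoyl}oxazolidin-2-one; 9 4-formyl-2-methoxyphenyl pivalate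
Product: 12 (S)-4-benzyl-3-{(2S,3E)-4-[4-(tert-butyldimethylsilyloxy)-3-methoxyphenyl]-2-[(S)-hydroxy(3-methoxy-4-pivaloyloxyphenyl)methyl]but-3-enoyl}oxazolidin-2-one, via Z-boron dienolate 10 (not isolated), via boron aldolate 11 (not isolated)
Conditions: n-Bu2BOTf, Et3N, CH2Cl2, −78 to 0 °C; 9, −78 to 0 °C; pH 7 buffer, MeOH, 30% H2O2, 0 °C
Reagents that add atoms: di-n-butylboron triflate, CCCCB(CCCC)OS(=O)(=O)C(F)(F)F (boron and butyl groups carried only by 10 and 11, none in 12)
Why: In this Evans syn aldol the Z-boron dienolate reacts at its α-carbon C8 through a closed Zimmerman–Traxler chair in which the benzyl group of the (S)-auxiliary shields one enolate face, which should set C7 as S and C8 in the configuration of the target with syn relative stereochemistry.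

**Step 6**
Reactants: 12 syn aldol imide
Product: 13 4-{(1S,2R,3E)-4-[4-(tert-butyldimethylsilyloxy)-3-methoxyphenyl]-1-hydroxy-2-(hydroxymethyl)but-3-en-1-yl}-2-methoxyphenyl pivalate
Conditions: LiBH4, H2O (1 equiv), Et2O–THF, 0 °C; aq NH4Cl
Reagents that add atoms: none
Why: Reductive removal of the Evans auxiliary with LiBH4 should hit the activated exocyclic imide carbonyl at 0 °C much faster than the hindered aryl pivalate and leaves C7 and C8 untouched (the C8 descriptor becomes R only because C9 drops in priority).

**Step 7**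
Reactants: 13 syn 1,3-diol; 14 dimethoxymethane
Product: 16 4-{(4S,5R)-5-[(E)-2-(4-(tert-butyldimethylsilyloxy)-3-methoxyphenyl)ethenyl]-1,3-dioxan-4-yl}-2-methoxyphenyl pivalate (cis), via primary methoxymethyl ether 15 (not isolated)
Conditions: 14 (5 equiv), Me3SiOTf (2.5 equiv), 2,6-lutidine (4 equiv), CH2Cl2, 0 °C
Reagents that add atoms: none
Why: This is transacetalisation of a 1,3-diol to its formaldehyde acetal under silyl triflate/lutidine conditions, where the oxocarbenium ions are held as weakly electrophilic lutidinium adducts that oxygen nucleophiles displace but a styrene does not, so the ring should close on oxygen without early Prins reaction or protonation of the styrene, and the syn diol maps onto the cis-4,5-disubstituted dioxane with no stereocentre touched.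

**Step 8**
Reactants: 16 cis-4-aryl-5-[(E)-styryl]-1,3-dioxane
Product: 19 4-{(1S,3aR,4S,6aR)-4-[4-(tert-butyldimethylsilyloxy)-3-methoxyphenyl]tetrahydro-1H,3H-furo[3,4-c]furan-1-yl}-2-methoxyphenyl pivalate, via O7 oxocarbenium triflate 17 (not isolated), via C7' benzylic cation triflate 18 (not isolated)
Conditions: Me3SiOTf (0.3 equiv), 2,6-di-tert-butyl-4-methylpyridine (0.1 equiv), 4 Å molecular sieves, CH2Cl2 (0.01 M), −78 to −30 °C; Et3N quench at −30 °C
Reagents that add atoms: trimethylsilyl triflate, C[Si](C)(C)OS(=O)(=O)C(F)(F)F (atoms carried only by 17 and 18, none in 19)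
Why: Proposed new method: Me3SiOTf silylates the less hindered primary acetal oxygen O9, the O9–C9' bond breaks to leave oxocarbenium ion 17 on O7, the styrene carbon C8' attacks C9' to give the quinone-methide-like para-silyloxybenzylic cation 18, and the silyl ether oxygen O9 captures C7' and returns Me3Si+ to triflate, so the step is a catalytic isomerisation in which no atom is gained or lost. The closest known reaction types are oxonium-Prins cyclisations of styrenyl homoallylic oxocarbenium ions to tetrahydrofurans with capture of the benzylic cation, Prins cascades terminated by a tethered oxygen nucleophile, and Lewis acid opening of unsymmetrical 1,3-dioxanes at the less hindered oxygen, but their union in a dioxane-to-furofuran rearrangement has not been shown. Ring A (O7–C7–C8–C8'–C9') closes in a five-membered mode that is exo to the styrene π bond and endo to the C9'=O7 bond, the aryl group steering charge to C7' and so overriding six-membered closure through C7', and ring B (O9–C9–C8–C8'–C7') closes by 5-exo-trig capture of the cation. C8' is controlled by C8 through antiperiplanar addition to the alkene: only the rotamer in which the C8–C9 bond eclipses the double bond holds C9' over one face of C8' and O9 over the opposite face of C7', so the charge is quenched as it builds and the C8/C8' junction is necessarily cis. C7' is controlled kinetically by allylic 1,3-strain in 18, which keeps H8' in the plane of the cation beside the aryl ring so that O9 adds to the face that leaves Ar2 exo, the same outcome as anti addition to the (E)-alkene, and the cold amine quench guards this centre against acid epimerisation. The step needs cleavage at O9 and not at O7 (which would lead to the isomeric bicycle in which one oxygen bridges C7 and C7' and the other C9 and C9') and no ionisation or 2-oxonia-Cope shift at C7, and the steric preference of the bulky silyl electrophile for the primary oxygen together with the electron-poor pivaloyloxy ring Ar1 should secure both.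

**Step 9**
Reactants: 19 furofuran with Ar1 pivalate and Ar2 silyl ether
Product: 20 4-{(1S,3aR,4S,6aR)-4-(4-hydroxy-3-methoxyphenyl)tetrahydro-1H,3H-furo[3,4-c]furan-1-yl}-2-methoxyphenyl pivalate
Conditions: Bu4NF, AcOH (1:1), THF, 0 °C
Reagents that add atoms: none
Why: Fluoride cleavage of an aryl silyl ether is fast at 0 °C, and the acetic acid buffer keeps the freed phenol protonated so that acyl transfer from the pivalate and base-induced opening at C7' should not occur.

**Step 10**
Reactants: 20 Ar2 phenol; 21 prenyl bromide (1-bromo-3-methylbut-2-ene)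
Product: 22 2-methoxy-4-{(1S,3aR,4S,6aR)-4-[3-methoxy-4-(3-methylbut-2-enyloxy)phenyl]tetrahydro-1H,3H-furo[3,4-c]furan-1-yl}phenyl pivalate
Conditions: K2CO3, acetone, rt to 40 °C
Reagents that add atoms: none
Why: In this Williamson ether synthesis the only free phenol, that of Ar2, is alkylated by SN2 attack at the primary allylic carbon, while the hindered pivalate should be inert to carbonate in an aprotic solvent.

**Step 11**
Reactants: 22 Ar1 pivalate with Ar2 prenyl ether
Product: 23 4-{(1S,3aR,4S,6aR)-4-[3-methoxy-4-(3-methylbut-2-enyloxy)phenyl]tetrahydro-1H,3H-furo[3,4-c]furan-1-yl}-2-methoxyphenol (target, 7S,7'S,8R,8'R)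
Conditions: NaOMe (1.2 equiv), MeOH, 0 °C to rt; AcOH
Reagents that add atoms: none
Why: Methoxide transesterification cleaves the activated aryl ester, and neither the prenyl ether nor the four stereocentres of the furofuran are sensitive to this base.

**Compound list**
1 | vanillin | COc1cc(C=O)ccc1O | starting material
2 | 4-(tert-butyldimethylsilyloxy)-3-methoxybenzaldehyde | COc1cc(C=O)ccc1O[Si](C)(C)C(C)(C)C | intermediate
3 | (2-carboxyethyl)triphenylphosphonium bromide | OC(=O)CC[P+](c1ccccc1)(c1ccccc1)c1ccccc1.[Br-] | starting material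
4 | sodium 3-(triphenylphosphoranylidene)propanoate | [Na+].[O-]C(=O)CC=P(c1ccccc1)(c1ccccc1)c1ccccc1 | intermediate
5 | (E)-4-[4-(tert-butyldimethylsilyloxy)-3-methoxyphenyl]but-3-enoic acid | COc1cc(/C=C/CC(=O)O)ccc1O[Si](C)(C)C(C)(C)C | intermediate
6 | (S)-4-benzyl-2-oxazolidinone | O=C1N[C@@H](Cc2ccccc2)CO1 | starting material
7 | mixed anhydride of 5 with pivalic acid | COc1cc(/C=C/CC(=O)OC(=O)C(C)(C)C)ccc1O[Si](C)(C)C(C)(C)C | intermediate
8 | (S)-4-benzyl-3-{(E)-4-[4-(tert-butyldimethylsilyloxy)-3-methoxyphenyl]but-3-enoyl}oxazolidin-2-one | COc1cc(/C=C/CC(=O)N2[C@@H](Cc3ccccc3)COC2=O)ccc1O[Si](C)(C)C(C)(C)C | intermediate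
9 | 4-formyl-2-methoxyphenyl pivalate | COc1cc(C=O)ccc1OC(=O)C(C)(C)C | intermediate
10 | di-n-butylboron (Z)-dienolate of 8 | CCCCB(CCCC)O/C(=C\C=C\c1ccc(O[Si](C)(C)C(C)(C)C)c(OC)c1)N1[C@@H](Cc2ccccc2)COC1=O | intermediate
11 | di-n-butylboron aldolate of 12 | COc1cc([C@@H](OB(CCCC)CCCC)[C@H](/C=C/c2ccc(O[Si](C)(C)C(C)(C)C)c(OC)c2)C(=O)N2[C@@H](Cc3ccccc3)COC2=O)ccc1OC(=O)C(C)(C)C | intermediate
12 | syn aldol imide (2S, carbinol S, auxiliary S) | COc1cc([C@@H](O)[C@H](/C=C/c2ccc(O[Si](C)(C)C(C)(C)C)c(OC)c2)C(=O)N2[C@@H](Cc3ccccc3)COC2=O)ccc1OC(=O)C(C)(C)C | intermediate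
13 | (1S,2R,3E)-syn 1,3-diol | COc1cc([C@@H](O)[C@@H](CO)/C=C/c2ccc(O[Si](C)(C)C(C)(C)C)c(OC)c2)ccc1OC(=O)C(C)(C)C | intermediate
14 | dimethoxymethane | COCOC | starting material
15 | primary (O9) methoxymethyl ether of 13 | COc1cc([C@@H](O)[C@@H](COCOC)/C=C/c2ccc(O[Si](C)(C)C(C)(C)C)c(OC)c2)ccc1OC(=O)C(C)(C)C | intermediate
16 | (4S,5R)-cis-4-aryl-5-[(E)-styryl]-1,3-dioxane (key-step precursor) | COc1cc([C@H]2OCOC[C@H]2/C=C/c2ccc(O[Si](C)(C)C(C)(C)C)c(OC)c2)ccc1OC(=O)C(C)(C)C | intermediate
17 | O7 methylidene oxonium triflate with O9 trimethylsilyl ether | COc1cc([C@@H]([O+]=C)[C@@H](CO[Si](C)(C)C)/C=C/c2ccc(O[Si](C)(C)C(C)(C)C)c(OC)c2)ccc1OC(=O)C(C)(C)C.[O-]S(=O)(=O)C(F)(F)F | intermediate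
18 | ring A tetrahydrofuran with C7' benzylic cation (triflate) cis to the C9 silyloxymethyl group | COc1cc([C@H]2OC[C@H]([CH+]c3ccc(O[Si](C)(C)C(C)(C)C)c(OC)c3)[C@@H]2CO[Si](C)(C)C)ccc1OC(=O)C(C)(C)C.[O-]S(=O)(=O)C(F)(F)F | intermediate
19 | furofuran with Ar1 pivalate and Ar2 silyl ether (key-step product) | COc1cc([C@H]2OC[C@H]3[C@@H]2CO[C@@H]3c2ccc(O[Si](C)(C)C(C)(C)C)c(OC)c2)ccc1OC(=O)C(C)(C)C | intermediate
20 | furofuran with Ar1 pivalate and free Ar2 phenol | COc1cc([C@H]2OC[C@H]3[C@@H]2CO[C@@H]3c2ccc(O)c(OC)c2)ccc1OC(=O)C(C)(C)C | intermediate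
21 | prenyl bromide | CC(C)=CCBr | starting material
22 | furofuran with Ar1 pivalate and Ar2 prenyl ether | COc1cc([C@H]2OC[C@H]3[C@@H]2CO[C@@H]3c2ccc(OCC=C(C)C)c(OC)c2)ccc1OC(=O)C(C)(C)C | intermediate
23 | CNP0185952.1, (7S,7'S,8R,8'R)-pinoresinol mono-prenyl ether | COc1cc([C@H]2OC[C@H]3[C@@H]2CO[C@@H]3c2ccc(OCC=C(C)C)c(OC)c2)ccc1O | target

**Step count**
Total step count: 11. Longest linear sequence: 10 (steps 1, 2, 3, 5, 6, 7, 8, 9, 10, 11). Step 4 is the side branch.

**Steps most likely to fail**

**1. Step 8.** Four processes could spoil it.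
- The acetal may open at O7, or the two oxocarbenium ions may equilibrate.
- Ring A may close from the rotamer that puts C7' trans to C9. Simple chair-like models favour this rotamer, and the resulting cation has no internal nucleophile, so elimination or oligomerisation would follow.
- The formaldehyde acetal may ionise too slowly at low temperature.
- The product may re-ionise at C7' and lose the exo configuration.

The fallback uses known chemistry and sets the C8/C8' relationship on a lactone instead of in a cation. It sets out from aldehydes 9 and 2 and comes back at 19.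
- L-Proline-catalysed cross-aldol reaction of methyl 4-oxobutanoate with 9 (DMF, 4 °C) should give the anti aldol aldehyde F1, with C8 configured as in the target.
- NaBH4 in MeOH, added to the same flask, reduces the aldehyde, and the new primary alcohol lactonises to the β-(hydroxybenzyl)butyrolactone F2.
- TBSOTf and 2,6-lutidine give the silyl ether F3.
- LiN(SiMe3)2 and then 2 (THF, −78 °C) add C7' to the lactone enolate carbon C8' trans to the C8 side chain. This is the relative configuration the cis-fused core requires, and it gives the aldol lactone F4. Its carbinol epimers do not matter.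
- LiAlH4 (THF, 0 °C) reduces lactone and pivalate to the phenolic triol F5.
- Camphorsulfonic acid in CH2Cl2 ionises both benzylic C–O bonds, each para to a donor oxygen. The two primary alcohols then close rings A and B by the established double cycloetherification of such 1,4-diaryl-2,3-bis(hydroxymethyl)butane-1,4-diol derivatives. C7 and C7' are reset to exo, giving the mono-silyl pinoresinol F6.
- PivCl and Et3N esterify its only free phenol to give 19.

**2. Step 7.** A free oxocarbenium ion may be intercepted by the styrene before the second oxygen closes the ring, or both hydroxyls may end up capped as acyclic methoxymethyl ethers.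

The fallback forms the two C–O bonds of the acetal one after the other by substitution and avoids a free cation. It sets out from 13 and comes back at 16.
- MOMCl (1.1 equiv) and i-Pr2NEt (CH2Cl2, 0 °C) alkylate the primary hydroxyl selectively, and 15 is now isolated.
- Me3SiOTf with 2,2'-bipyridyl (CH2Cl2, 0 °C) exchanges its methoxy group for the heterocycle to give the bipyridinium salt F7.
- F7 is too weak an electrophile for an alkene. The neighbouring C7 oxygen displaces the heterocycle and closes 16.

**3. Step 5.** After enolisation the double bond may migrate into conjugation with the imide, the dienolate may attack through its γ-carbon, or the doubly activated C8–H may epimerise on work-up.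

The fallback performs the aldol first and attaches Ar2 afterwards. It sets out from 6, 9 and 2 and comes back at 12.
- n-BuLi and (E)-crotonyl chloride convert 6 into the crotonyl imide F8.
- Deconjugative enolisation of F8 with n-Bu2BOTf and Et3N, followed by α-selective Evans syn aldol reaction with 9, should give the α-vinyl aldol F9.
- Methylenetriphenylphosphorane converts 2 into the silyloxystyrene F10.
- Cross metathesis of F9 with F10 (second-generation Hoveyda–Grubbs catalyst, 1,4-benzoquinone, CH2Cl2, 40 °C) should give the (E)-styrene 12.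
- This path also bypasses steps 2 and 3.

**Further compounds**
F1 | step 8 | methyl (3S,4R)-3-formyl-4-hydroxy-4-(3-methoxy-4-pivaloyloxyphenyl)butanoate | COc1cc([C@H](O)[C@@H](C=O)CC(=O)OC)ccc1OC(=O)C(C)(C)C
F2 | step 8 | (4R)-4-[(R)-hydroxy(3-methoxy-4-pivaloyloxyphenyl)methyl]dihydrofuran-2(3H)-one | COc1cc([C@H](O)[C@H]2COC(=O)C2)ccc1OC(=O)C(C)(C)C
F3 | step 8 | O7 tert-butyldimethylsilyl ether of F2 | COc1cc([C@H](O[Si](C)(C)C(C)(C)C)[C@H]2COC(=O)C2)ccc1OC(=O)C(C)(C)C
F4 | step 8 | trans-α,β-disubstituted lactone from aldol addition of F3 to 2 (C7' carbinol epimers) | COc1cc([C@H](O[Si](C)(C)C(C)(C)C)[C@H]2COC(=O)[C@@H]2C(O)c2ccc(O[Si](C)(C)C(C)(C)C)c(OC)c2)ccc1OC(=O)C(C)(C)C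
F5 | step 8 | phenolic triol from reduction of F4 | COc1cc([C@H](O[Si](C)(C)C(C)(C)C)[C@@H](CO)[C@H](CO)C(O)c2ccc(O[Si](C)(C)C(C)(C)C)c(OC)c2)ccc1O
F6 | step 8 | pinoresinol mono-silyl ether (Ar2 silyl ether, Ar1 free phenol) | COc1cc([C@H]2OC[C@H]3[C@@H]2CO[C@@H]3c2ccc(O[Si](C)(C)C(C)(C)C)c(OC)c2)ccc1O
F7 | step 7 | 1-(alkoxymethyl)-2,2'-bipyridinium triflate derived from 15 | COc1cc([C@@H](O)[C@@H](COC[n+]2ccccc2-c2ccccn2)/C=C/c2ccc(O[Si](C)(C)C(C)(C)C)c(OC)c2)ccc1OC(=O)C(C)(C)C.[O-]S(=O)(=O)C(F)(F)F
F8 | step 5 | (S)-4-benzyl-3-[(E)-but-2-enoyl]oxazolidin-2-one | C/C=C/C(=O)N1[C@@H](Cc2ccccc2)COC1=O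
F9 | step 5 | α-vinyl syn aldol imide from F8 and 9 | COc1cc([C@@H](O)[C@H](C=C)C(=O)N2[C@@H](Cc3ccccc3)COC2=O)ccc1OC(=O)C(C)(C)C
F10 | step 5 | 4-(tert-butyldimethylsilyloxy)-3-methoxystyrene | COc1cc(C=C)ccc1O[Si](C)(C)C(C)(C)C
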